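**Retrosynthetic overview**
1. Target ⇒ inversion of the single allylic lactone C–O centre (Mitsunobu re-lactonisation) ⇒ symmetric homodimer ⇒ endo Diels–Alder dimerisation of two molecules of a guaianolide cyclopentadiene monomer.
2. Monomer ⇒ hydroazulenone lactone by 1,2-reduction and dehydration.
3. Hydroazulenone ⇒ key disconnection C1–C10 (guaiane numbering): 7-exo cyclisation of an α-hydroxyalkyl radical onto an acyclic cis-enedione, then aldol condensation (C4–C5) to close the cyclopentenone.
4. Enedione ⇒ 2,5-dialkylfuran ⇒ Friedel–Crafts union of 2-ethylfuran with a lactone acetal; lactone stereotriad ⇒ menthyloxybutenolide by tandem conjugate addition/methylation.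
5. Ring order: γ-lactone → seven-membered ring → cyclopentenone → norbornene core (dimerisation) → re-closure of one lactone with inversion.

Assumption: the SMILES is taken literally; as written, the lactone of the cyclopentene (dienophile-derived) half is cis-fused, its O-bearing carbon being epimeric to the same carbon of the norbornene half, so the symmetric dimer is corrected at that one centre at the end.

**Route**

Step 1
Reactants: 1 5-hydroxyfuran-2(5H)-one
Product: 2 (5S)-5-{[(1S,2R,5S)-5-methyl-2-(propan-2-yl)cyclohexyl]oxy}furan-2(5H)-one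
Conditions: (+)-menthol (1.1 equiv), TsOH·H2O (2 mol %), toluene, 110 °C, Dean–Stark; crystallise (hexane), mother liquor re-equilibrated with TsOH
Reagents that add atoms: (+)-menthol, CC(C)[C@H]1CC[C@H](C)C[C@@H]1O
Why: Acid-catalysed acetalisation of the lactol gives both acetal epimers, which interconvert under the acid, so the (5S) epimer is collected by crystallisation-induced diastereomer transformation as for the known enantiomeric menthyloxybutenolide, and this acetal carbon is the only external source of chirality in the route.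

Step 2
Reactants: 2 (5S)-5-(d-menthyloxy)furan-2(5H)-one; 3 but-3-en-1-ylmagnesium bromide
Product: 4 (3S,4S,5S)-4-(but-3-en-1-yl)-3-methyl-5-{[(1S,2R,5S)-5-methyl-2-(propan-2-yl)cyclohexyl]oxy}oxolan-2-one
Conditions: 3 (1.5 equiv), CuBr·SMe2 (10 mol %), THF, −78 °C; then MeI (5 equiv), DMPU, −78 → −20 °C
Reagents that add atoms: iodomethane, CI
Why: CuBr·SMe2-catalysed conjugate addition of the Grignard reagent occurs anti to the menthyloxy group (sets C4) and the enolate is methylated anti to the new butenyl group (sets C3), the classical tandem 1,4-addition/enolate alkylation on a 5-alkoxybutenolide.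

Step 3
Reactants: 4 all-trans menthyloxy lactone; 5 2-ethylfuran
Product: 6 (3S,4S,5S)-4-(but-3-en-1-yl)-5-(5-ethylfuran-2-yl)-3-methyloxolan-2-one
Conditions: 5 (3 equiv), TMSOTf (10 mol %), CH2Cl2, −40 → 0 °C
Reagents that add atoms: none
Why: Ionisation of the lactone acetal gives an acyloxocarbenium ion that the free α-position of 2-ethylfuran attacks anti to the neighbouring butenyl group (Friedel–Crafts-type acetal substitution), which fixes the 4,5-trans lactone and releases the auxiliary.

Step 4
Reactants: 6 butenyl furyl lactone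
Product: 7 (3S,4S,5S)-5-(5-ethylfuran-2-yl)-4-(3-hydroxybutyl)-3-methyloxolan-2-one (both carbinol epimers)
Conditions: Co(acac)2 (20 mol %), PhSiH3 (2 equiv), O2 (1 atm), THF, 23 °C
Reagents that add atoms: dioxygen, O=O
Why: Mukaiyama hydration (hydrogen-atom transfer to the terminal alkene from the cobalt hydride made from Co(acac)2 and PhSiH3, O2 trapping of the secondary radical, reduction) gives the Markovnikov alcohol as both epimers, which does not matter because this carbon is planarised in step 6.

Step 5
Reactants: 7 furyl lactone alcohol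
Product: 8 (3S,4S,5S)-4-(3-hydroxybutyl)-3-methyl-5-[(2Z)-4-oxohex-2-enoyl]oxolan-2-one
Conditions: mCPBA (1.05 equiv), CH2Cl2, 0 °C
Reagents that add atoms: 3-chloroperbenzoic acid, OOC(=O)c1cccc(Cl)c1
Why: Peracid oxidation of a 2,5-dialkylfuran (epoxidation, then ring opening) unmasks the cis-1,4-enedione without touching the lactone or the alcohol, and no stereocentre is formed.

Step 6
Reactants: 8 cis-enedione lactone alcohol
Product: 10 (3S,3aS,6S,6aR,9bS)-6-hydroxy-3,6,9-trimethyl-3,3a,4,5,6,6a,7,9b-octahydroazuleno[4,5-b]furan-2,8-dione, via cycloheptanone diketone 9 (not isolated)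
Conditions: (nBu4N)4[W10O32] (2 mol %), MeCN (0.01 M), 390 nm LED, N2, 23 °C; then pyrrolidine (30 mol %), AcOH (30 mol %), 45 °C
Reagents that add atoms: none
Why: Proposed new method: photoexcited (nBu4N)4[W10O32] abstracts the hydridic carbinol C–H (closest known reaction: (nBu4N)4[W10O32]-photocatalysed Giese hydroalkylation of electron-poor alkenes with alcohols), the planar α-hydroxyalkyl radical from either carbinol epimer closes 7-exo-trig onto the enedione carbon next to the lactone-bearing ketone through a chair-like transition state locked by the trans-lactone, with the methyl group anti to the 2-oxobutyl branch and that branch pseudo-equatorial (sets the tertiary carbinol and the adjacent ring CH, the latter also correctable by enolisation), back hydrogen transfer from the reduced catalyst closes the cycle, and enamine-mediated intramolecular aldol condensation of the 1,4-diketone then forms the 2-methylcyclopentenone.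

Step 7
Reactants: 10 hydroazulenone lactone
Product: 11 (3S,3aS,6S,6aR,8S,9bS)-6,8-dihydroxy-3,6,9-trimethyl-3a,4,5,6,6a,7,8,9b-octahydroazuleno[4,5-b]furan-2(3H)-one
Conditions: NaBH4, CeCl3·7H2O, MeOH, −40 °C
Reagents that add atoms: none
Why: Luche 1,2-reduction of the enone leaves the lactone untouched, hydride arriving anti to the substituent at C6a to give mainly the 8S alcohol, and either epimer serves because this centre is removed in step 8.

Step 8
Reactants: 11 allylic alcohol (2 molecules for each molecule of 14; both halves of 14 come from it)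
Product: 14 Diels–Alder homodimer (both lactones trans-fused), via allylic mesylate 12 (not isolated), via cyclopentadiene monomer 13 (not isolated)
Conditions: MsCl (1.2 equiv), Et3N (3 equiv), CH2Cl2, −10 → 23 °C; aqueous work-up, concentrate; neat, 23 °C, 7–10 d
Reagents that add atoms: second molecule of cyclopentadiene monomer 13 (the dienophile; made in the same flask from a second molecule of 11), C1=CC(C)=C2[C@H]3OC(=O)[C@@H](C)[C@@H]3CC[C@](C)(O)[C@@H]21
Why: The secondary allylic alcohol is mesylated (the tertiary alcohol does not react) and loses methanesulfonic acid to give the cyclopentadiene; two molecules of this diene then combine on standing neat in the regio- and endo-selective Diels–Alder dimerisation expected for such guaianolide dienes, the disubstituted C=C of one molecule adding across the diene of the other with each partner reacting on the face anti to its carbinol-bearing ring carbon, which sets the four new stereocentres of the norbornene core.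

Step 9
Reactants: 14 homodimer
Product: 15 bis(γ-hydroxy acid) of 14
Conditions: LiOH·H2O (6 equiv), THF/H2O 3:1, 23 °C; 1 M HCl to pH 4 at 0 °C, fast EtOAc extraction, used at once
Reagents that add atoms: lithium hydroxide, [Li+].[OH-]
Why: Saponification by acyl–oxygen cleavage opens both γ-lactones without touching any stereocentre, and the bis(hydroxy acid) is kept cold and used immediately to limit relactonisation.

Step 10
Reactants: 15 bis(γ-hydroxy acid)
Product: 16 absinthin as given (target)
Conditions: PPh3 (3 equiv), DIAD (3 equiv), THF (0.005 M), 0 °C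
Reagents that add atoms: none
Why: Mitsunobu lactonisation activates the less hindered allylic secondary alcohol of the cyclopentene half as its alkoxyphosphonium ion, which the carboxylate displaces with inversion (5-exo-tet, giving the cis-fused lactone), whereas the neopentyl alcohol next to the quaternary carbon of the norbornene half cannot undergo SN2 displacement and relactonises with retention through the acyloxyphosphonium ion.

**Compound list**
1 | 5-hydroxyfuran-2(5H)-one (racemic lactol) | OC1OC(=O)C=C1 | starting material
2 | (5S)-5-{[(1S,2R,5S)-5-methyl-2-(propan-2-yl)cyclohexyl]oxy}furan-2(5H)-one | CC(C)[C@H]1CC[C@H](C)C[C@@H]1O[C@H]1OC(=O)C=C1 | intermediate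
3 | but-3-en-1-ylmagnesium bromide | C=CCC[Mg]Br | starting material
4 | (3S,4S,5S)-4-(but-3-en-1-yl)-3-methyl-5-{[(1S,2R,5S)-5-methyl-2-(propan-2-yl)cyclohexyl]oxy}oxolan-2-one | CC(C)[C@H]1CC[C@H](C)C[C@@H]1O[C@H]1OC(=O)[C@@H](C)[C@@H]1CCC=C | intermediate
5 | 2-ethylfuran | CCc1ccco1 | starting material
6 | (3S,4S,5S)-4-(but-3-en-1-yl)-5-(5-ethylfuran-2-yl)-3-methyloxolan-2-one | CCc1ccc(o1)[C@H]1OC(=O)[C@@H](C)[C@@H]1CCC=C | intermediate
7 | (3S,4S,5S)-5-(5-ethylfuran-2-yl)-4-(3-hydroxybutyl)-3-methyloxolan-2-one (both epimers at the side-chain carbinol) | CCc1ccc(o1)[C@H]1OC(=O)[C@@H](C)[C@@H]1CCC(C)O | intermediate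
8 | (3S,4S,5S)-4-(3-hydroxybutyl)-3-methyl-5-[(2Z)-4-oxohex-2-enoyl]oxolan-2-one (both carbinol epimers) | CCC(=O)/C=C\C(=O)[C@H]1OC(=O)[C@@H](C)[C@@H]1CCC(C)O | intermediate
9 | (3S,3aS,6S,7S,8aS)-6-hydroxy-3,6-dimethyl-7-(2-oxobutyl)hexahydro-2H-cyclohepta[b]furan-2,8(3H)-dione | O=C1[C@H]2OC(=O)[C@@H](C)[C@@H]2CC[C@](C)(O)[C@@H]1CC(=O)CC | intermediate (not isolated)
10 | (3S,3aS,6S,6aR,9bS)-6-hydroxy-3,6,9-trimethyl-3,3a,4,5,6,6a,7,9b-octahydroazuleno[4,5-b]furan-2,8-dione | O=C1C(C)=C2[C@H]3OC(=O)[C@@H](C)[C@@H]3CC[C@](C)(O)[C@@H]2C1 | intermediate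
11 | (3S,3aS,6S,6aR,8S,9bS)-6,8-dihydroxy-3,6,9-trimethyl-3a,4,5,6,6a,7,8,9b-octahydroazuleno[4,5-b]furan-2(3H)-one | O[C@@H]1C(C)=C2[C@H]3OC(=O)[C@@H](C)[C@@H]3CC[C@](C)(O)[C@@H]2C1 | intermediate
12 | 8-O-methanesulfonate of 11 | CS(=O)(=O)O[C@@H]1C(C)=C2[C@H]3OC(=O)[C@@H](C)[C@@H]3CC[C@](C)(O)[C@@H]2C1 | intermediate (not isolated)
13 | (3S,3aS,6S,6aR,9bS)-6-hydroxy-3,6,9-trimethyl-3a,4,5,6,6a,9b-hexahydroazuleno[4,5-b]furan-2(3H)-one (cyclopentadiene monomer) | C1=CC(C)=C2[C@H]3OC(=O)[C@@H](C)[C@@H]3CC[C@](C)(O)[C@@H]21 | intermediate (not isolated)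
14 | endo Diels–Alder homodimer of 13: the structure of 16 except that the lactone of the cyclopentene half is trans-fused (its O-bearing CH has the opposite configuration) | CC1=C[C@@H]2[C@H]3[C@H](C(C)=C4[C@H]5OC(=O)[C@@H](C)[C@@H]5CC[C@](C)(O)[C@@H]43)[C@@]13[C@@H]2[C@@](C)(O)CC[C@H]1[C@H](C)C(=O)O[C@@H]13 | intermediate
15 | bis(γ-hydroxy acid) from 14: both lactones opened to a secondary alcohol and a 2-propanoic acid side chain, all configurations as in 14 | CC1=C[C@@H]2[C@H]3[C@H](C(C)=C4[C@@H](O)[C@H]([C@H](C)C(=O)O)CC[C@](C)(O)[C@@H]43)[C@@]13[C@@H]2[C@@](C)(O)CC[C@@H]([C@H](C)C(=O)O)[C@@H]3O | intermediate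
16 | absinthin as given: cis-fused lactone on the cyclopentene half, trans-fused lactone on the norbornene half | CC1=C[C@@H]2[C@H]3[C@H](C(C)=C4[C@@H]5OC(=O)[C@@H](C)[C@@H]5CC[C@](C)(O)[C@@H]43)[C@@]13[C@@H]2[C@@](C)(O)CC[C@H]1[C@H](C)C(=O)O[C@@H]13 | target

**Step count and risks**
Total step count: 10. Longest linear sequence: 10 steps (1 → 16).

The three steps most likely to fail are step 6, step 10 and step 3.

In step 6 the 7-exo radical closure has no direct precedent. The very reducible enedione may instead accept an electron from the reduced (nBu4N)4[W10O32] or from the α-hydroxyalkyl radical, and 8-endo closure onto the other enedione carbon or a 1,5-hydrogen shift from the α-acyloxy C–H can compete. The fallback sets out from 8 and builds the five-membered ring first. Et3N-mediated intramolecular aldol addition of the ethyl-ketone enolate onto the lactone-bearing ketone (attack anti to the lactone C–O bond) gives the 4-hydroxycyclopentenone lactone F1. The same (nBu4N)4[W10O32] hydrogen-atom transfer then sends the carbinol radical onto the β-carbon of this rigid, much less reducible cyclic enone, necessarily cis to the tether, to give the tricyclic β-hydroxy ketone F2. E1cB loss of water (DBU, CH2Cl2) returns the route at 10.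

In step 10 the allylic alcohol may lactonise with retention through carboxyl activation, giving back 14, or may ionise. The fallback sets out from 15. MnO2 in CH2Cl2 oxidises only the allylic secondary alcohol, while the other hydroxy acid relactonises, to give the enone acid F3. NaBH4/CeCl3·7H2O reduction from the less hindered face gives the epimeric allylic hydroxy acid F4, which closes with retention under catalytic TsOH and so comes back to the route at 16. Alcohol of the original configuration returns 14 for recycling.

In step 3 the acyloxocarbenium ion may form too sluggishly, or the furan may oligomerise under acid. The fallback sets out from 4. Aqueous trifluoroacetic acid hydrolyses the acetal to the lactol F5 and frees the auxiliary. (5-Ethylfuran-2-yl)lithium F6 (from 5 and nBuLi, 2.2 equiv, THF, −78 °C) adds to the ring-opened aldehyde carboxylate, and work-up with aqueous HCl gives the furyl hydroxy acid F7. Catalytic TsOH in benzene lactonises it and equilibrates the furfuryl C–O centre to the all-trans lactone, rejoining the route at 6.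

Further compounds
F1 | step 6 | (3S,4S,5S)-4-(3-hydroxybutyl)-5-[(1S,5S)-1-hydroxy-5-methyl-4-oxocyclopent-2-en-1-yl]-3-methyloxolan-2-one | C[C@@H]1C(=O)C=C[C@@]1(O)[C@H]1OC(=O)[C@@H](C)[C@@H]1CCC(C)O
F2 | step 6 | (3S,3aS,6S,6aS,9S,9aS,9bS)-6,9a-dihydroxy-3,6,9-trimethyldecahydroazuleno[4,5-b]furan-2,8-dione | O=C1[C@@H](C)[C@]2(O)[C@H]3OC(=O)[C@@H](C)[C@@H]3CC[C@](C)(O)[C@@H]2C1
F3 | step 10 | enone acid: 14 with the lactone of the cyclopentene half opened to the free acid and its carbinol carbon oxidised to the conjugated ketone | CC1=C[C@@H]2[C@H]3[C@H](C(C)=C4C(=O)[C@H]([C@H](C)C(=O)O)CC[C@](C)(O)[C@@H]43)[C@@]13[C@@H]2[C@@](C)(O)CC[C@H]1[C@H](C)C(=O)O[C@@H]13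
F4 | step 10 | allylic hydroxy acid epimeric at the carbinol carbon to the cyclopentene half of 15, norbornene-half lactone closed | CC1=C[C@@H]2[C@H]3[C@H](C(C)=C4[C@H](O)[C@H]([C@H](C)C(=O)O)CC[C@](C)(O)[C@@H]43)[C@@]13[C@@H]2[C@@](C)(O)CC[C@H]1[C@H](C)C(=O)O[C@@H]13
F5 | step 3 | (3S,4S)-4-(but-3-en-1-yl)-5-hydroxy-3-methyloxolan-2-one (both anomers) | OC1OC(=O)[C@@H](C)[C@@H]1CCC=C
F6 | step 3 | (5-ethylfuran-2-yl)lithium | [Li]c1ccc(CC)o1
F7 | step 3 | (2S,3S)-3-[(5-ethylfuran-2-yl)(hydroxy)methyl]-2-methylhept-6-enoic acid (both carbinol epimers) | CCc1ccc(o1)C(O)[C@@H](CCC=C)[C@H](C)C(=O)O
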